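**Retrosynthetic overview**
1. The last three operations are global desilylation, a 1,3-syn reduction of a C11 ketone under C13-OH control, and N–O cleavage of a macrocyclic 2-isoxazoline.
2. Enabling feature: C11(OH)–C12H2–C13(OH)–C14(OH), a syn-1,3-diol across the C12 methylene with a syn carbinol next to it, is the retron of a 5-(1-hydroxyalkyl)-2-isoxazoline (C3 = C11, C4 = C12, C5 = C13). The 28-membered lactone is therefore closed by an intramolecular nitrile oxide cycloaddition (C11 nitrile oxide onto the C12=C13 vinyl group), steered by the free C14 hydroxyl as its magnesium alkoxide.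
3. The seco oxime comes from a Stille union (C19–C20) of a C12–C19 dienylstannane (16Z alkene by anti-carbomagnesiation, C14 by Felkin vinyl addition) with a C20–C27 trienyl iodide that is already esterified (C1–O, Yamaguchi) to the C1–C11 acid.
4. The C1–C11 acid: one iridium catalyst system, used three times in an allylation/ozonolysis loop, sets C9, C7 and C5; an Evans syn-aldol sets C2/C3 and brings in C1′.
5. Ring order: no ring exists before the key step; the isoxazoline (5-membered) and the macrolactone ring (28-membered) close in the same operation, and the isoxazoline is opened again one step later.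

Key step: step 38

Remark: TBS = tert-butyldimethylsilyl. Locants C1–C27 and C1′ are those of the macrolactone (C1 = lactone carbonyl, C27 = carbinol carbon bearing the ring oxygen). The C16=C17 bond is built as written in the target (C15 and C18 cis, 16Z). Oxime C=N geometry is left undefined because it is lost in the nitrile oxide.

**A. C1–C11 acid**

Step 1
Reactants: 1 3-(TBS-oxy)propan-1-ol
Product: 2 (S)-1-(TBS-oxy)hex-5-en-3-ol
Conditions: allyl acetate, [Ir(cod)Cl]2 (2.5 mol %), (S)-Cl,MeO-BIPHEP (5 mol %), 4-chloro-3-nitrobenzoic acid (10 mol %), Cs2CO3 (20 mol %), THF, 100 °C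
Reagents that add atoms: allyl acetate, C=CCOC(C)=O
Why: Iridium-catalysed transfer-hydrogenative allylation from the alcohol oxidation level (Krische allylation), in which the transient aldehyde is allylated by the chiral π-allyl-iridium complex; the ligand enantiomer is the one chosen to give the S carbinol (C9).

Step 2
Reactants: 2 (S)-1-(TBS-oxy)hex-5-en-3-ol
Product: 3 (S)-4,6-bis(TBS-oxy)hex-1-ene
Conditions: TBSOTf, 2,6-lutidine, CH2Cl2, −78 to 0 °C
Reagents that add atoms: tert-butyldimethylsilyl triflate, CC(C)(C)[Si](C)(C)OS(=O)(=O)C(F)(F)F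
Why: Silylation of a secondary alcohol with a silyl triflate and a hindered base; no stereocentre is touched.

Step 3
Reactants: 3 (S)-4,6-bis(TBS-oxy)hex-1-ene
Product: 5 (S)-3,5-bis(TBS-oxy)pentan-1-ol, via aldehyde 4 (not isolated)
Conditions: O3, CH2Cl2/MeOH, −78 °C; then NaBH4, −78 °C to rt
Reagents that add atoms: ozone, [O-][O+]=O
Why: Ozonolysis of the terminal alkene with reductive work-up gives the primary alcohol needed for the next allylation, and silyl ethers are inert to both reagents.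

Step 4
Reactants: 5 (S)-3,5-bis(TBS-oxy)pentan-1-ol
Product: 6 (4S,6R)-6,8-bis(TBS-oxy)oct-1-en-4-ol
Conditions: allyl acetate, [Ir(cod)Cl]2, (S)-Cl,MeO-BIPHEP, 4-chloro-3-nitrobenzoic acid, Cs2CO3, THF, 100 °C
Reagents that add atoms: allyl acetate, C=CCOC(C)=O
Why: Second Krische allylation; catalyst control with the same ligand enantiomer should set C7 syn to C9, and starting from the alcohol keeps the β-silyloxy aldehyde at low concentration.

Step 5
Reactants: 6 (4S,6R)-6,8-bis(TBS-oxy)oct-1-en-4-ol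
Product: 7 (4S,6R)-4,6,8-tris(TBS-oxy)oct-1-ene
Conditions: TBSOTf, 2,6-lutidine, CH2Cl2, −78 to 0 °C
Reagents that add atoms: tert-butyldimethylsilyl triflate, CC(C)(C)[Si](C)(C)OS(=O)(=O)C(F)(F)F
Why: Silylation of the new secondary alcohol as in step 2.

Step 6
Reactants: 7 (4S,6R)-4,6,8-tris(TBS-oxy)oct-1-ene
Product: 9 (3S,5R)-3,5,7-tris(TBS-oxy)heptan-1-ol, via aldehyde 8 (not isolated)
Conditions: O3, CH2Cl2/MeOH, −78 °C; then NaBH4, −78 °C to rt
Reagents that add atoms: ozone, [O-][O+]=O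
Why: Ozonolysis with reductive work-up, as in step 3.

Step 7
Reactants: 9 (3S,5R)-3,5,7-tris(TBS-oxy)heptan-1-ol
Product: 10 (4R,6S,8R)-6,8,10-tris(TBS-oxy)dec-1-en-4-ol
Conditions: allyl acetate, [Ir(cod)Cl]2, (R)-Cl,MeO-BIPHEP, 4-chloro-3-nitrobenzoic acid, Cs2CO3, THF, 100 °C
Reagents that add atoms: allyl acetate, C=CCOC(C)=O
Why: Third Krische allylation; the enantiomeric ligand should override the substrate and set C5 anti to C7.

Step 8
Reactants: 10 (4R,6S,8R)-6,8,10-tris(TBS-oxy)dec-1-en-4-ol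
Product: 11 (4R,6S,8R)-4,6,8,10-tetrakis(TBS-oxy)dec-1-ene
Conditions: TBSOTf, 2,6-lutidine, CH2Cl2, −78 to 0 °C
Reagents that add atoms: tert-butyldimethylsilyl triflate, CC(C)(C)[Si](C)(C)OS(=O)(=O)C(F)(F)F
Why: Silylation of the secondary alcohol as in step 2.

Step 9
Reactants: 11 (4R,6S,8R)-4,6,8,10-tetrakis(TBS-oxy)dec-1-ene
Product: 12 (3S,5R,7R)-3,5,7,9-tetrakis(TBS-oxy)nonanal
Conditions: O3, CH2Cl2, −78 °C; then PPh3, −78 °C to rt
Reagents that add atoms: ozone, [O-][O+]=O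
Why: Ozonolysis with phosphine work-up stops at the C3 aldehyde, which is used at once to avoid β-elimination.

Step 10
Reactants: 13 methyl 3-oxooctanoate
Product: 14 methyl (S)-3-hydroxyoctanoate
Conditions: H2 (50 atm), RuCl2[(S)-BINAP] (0.1 mol %), MeOH, 50 °C
Reagents that add atoms: none
Why: Noyori asymmetric hydrogenation of a β-keto ester, in which the (S)-BINAP–ruthenium catalyst delivers hydrogen to one face of the chelated ketone and sets C1′ (S).

Step 11
Reactants: 14 methyl (S)-3-hydroxyoctanoate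
Product: 15 methyl (S)-3-(TBS-oxy)octanoate
Conditions: TBSCl, imidazole, DMF, rt
Reagents that add atoms: tert-butyldimethylsilyl chloride, CC(C)(C)[Si](C)(C)Cl
Why: Standard imidazole-promoted silylation of a secondary alcohol.

Step 12
Reactants: 15 methyl (S)-3-(TBS-oxy)octanoate
Product: 16 (S)-3-(TBS-oxy)octanoic acid
Conditions: LiOH, THF/MeOH/H2O, rt; 1 M HCl
Reagents that add atoms: lithium hydroxide, [Li+].[OH-]
Why: Saponification of a methyl ester; the β-silyl ether survives cold aqueous hydroxide.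

Step 13
Reactants: 16 (S)-3-(TBS-oxy)octanoic acid; 17 (R)-4-benzyloxazolidin-2-one
Product: 19 (R)-4-benzyl-3-[(S)-3-(TBS-oxy)octanoyl]oxazolidin-2-one, via mixed pivalic anhydride 18 (not isolated)
Conditions: PivCl, Et3N, THF, −20 °C; then LiCl, 17, rt
Reagents that add atoms: none
Why: N-Acylation of the oxazolidinone through the mixed pivalic anhydride (lithium chloride/triethylamine protocol), which attacks the less hindered carbonyl.

Step 14
Reactants: 19 (R)-4-benzyl-3-[(S)-3-(TBS-oxy)octanoyl]oxazolidin-2-one; 12 (3S,5R,7R)-3,5,7,9-tetrakis(TBS-oxy)nonanal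
Product: 20 Evans syn-aldol adduct: (R)-4-benzyl-3-acyloxazolidin-2-one whose acyl group is the C1–C11 chain with free C3-OH and TBS ethers at O1′ O5 O7 O9 O11
Conditions: Bu2BOTf, Et3N, CH2Cl2, 0 °C; 12, −78 to 0 °C; pH 7 buffer, MeOH, H2O2
Reagents that add atoms: none
Why: Evans syn-aldol reaction, in which the Z-boron enolate of the (R)-benzyl imide reacts through a Zimmerman–Traxler chair so that the auxiliary fixes C2 and C3 (2,3-syn, configured as in the target) while the β-silyloxy groups of both partners are spectators.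

Step 15
Reactants: 20 Evans syn-aldol adduct
Product: 21 3-hydroxy acid: C1–C11 acid with free C3-OH and TBS ethers at O1′ O5 O7 O9 O11
Conditions: LiOH, H2O2, THF/H2O, 0 °C; Na2SO3; 1 M HCl
Reagents that add atoms: lithium hydroperoxide (from LiOH and H2O2), [Li+].[O-]O
Why: Hydroperoxide cleavage of the imide at the exocyclic carbonyl releases the acid and the auxiliary without epimerising C2.

Step 16
Reactants: 21 3-hydroxy acid
Product: 23 (2R,3S,5S,7R,9R)-3,5,7,9,11-pentakis(TBS-oxy)-2-[(S)-1-(TBS-oxy)hexyl]undecanoic acid, via silyl ester 22 (not isolated)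
Conditions: TBSOTf, 2,6-lutidine, CH2Cl2, 0 °C; then K2CO3, MeOH/H2O, 0 °C
Reagents that add atoms: tert-butyldimethylsilyl triflate, CC(C)(C)[Si](C)(C)OS(=O)(=O)C(F)(F)F
Why: Exhaustive silylation followed by selective methanolysis of the labile silyl ester leaves the C3 silyl ether and the free acid.

**B. C20–C27 trienyl iodide**

Step 17
Reactants: 24 methyl (R)-3-hydroxybutanoate
Product: 25 methyl (2R,3R)-3-hydroxy-2-methylbutanoate
Conditions: LDA (2.2 equiv), THF, −78 to −20 °C; MeI, DMPU, −78 to 0 °C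
Reagents that add atoms: iodomethane, CI
Why: Fráter–Seebach alkylation, in which the chelated dianion of the β-hydroxy ester is methylated anti to the carbinol oxygen and sets C26 anti to C27.

Step 18
Reactants: 25 methyl (2R,3R)-3-hydroxy-2-methylbutanoate
Product: 26 methyl (2R,3R)-3-(TBS-oxy)-2-methylbutanoate
Conditions: TBSCl, imidazole, DMF, rt
Reagents that add atoms: tert-butyldimethylsilyl chloride, CC(C)(C)[Si](C)(C)Cl
Why: Standard silylation of a secondary alcohol.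

Step 19
Reactants: 26 methyl (2R,3R)-3-(TBS-oxy)-2-methylbutanoate
Product: 27 (2R,3R)-3-(TBS-oxy)-2-methylbutanal
Conditions: DIBAL, CH2Cl2, −78 °C; Rochelle salt
Reagents that add atoms: none
Why: Partial DIBAL reduction stops at the aldehyde because the tetrahedral aluminium hemiacetal is stable at −78 °C, and the α-stereocentre is kept at that temperature.

Step 20
Reactants: 27 (2R,3R)-3-(TBS-oxy)-2-methylbutanal
Product: 28 ethyl (2E,4E,6S,7R)-7-(TBS-oxy)-6-methylocta-2,4-dienoate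
Conditions: triethyl 4-phosphonocrotonate, LiHMDS, THF, −78 to 0 °C
Reagents that add atoms: triethyl 4-phosphonocrotonate, CCOC(=O)/C=C/CP(=O)(OCC)OCC
Why: Vinylogous Horner–Wadsworth–Emmons olefination with a stabilised phosphonate anion should give the (2E,4E)-dienoate.

Step 21
Reactants: 28 ethyl (2E,4E,6S,7R)-7-(TBS-oxy)-6-methylocta-2,4-dienoate
Product: 29 (2E,4E,6S,7R)-7-(TBS-oxy)-6-methylocta-2,4-dien-1-ol
Conditions: DIBAL, CH2Cl2, −78 °C
Reagents that add atoms: none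
Why: 1,2-Reduction of a conjugated ester with DIBAL gives the dienol without touching the diene.

Step 22
Reactants: 29 (2E,4E,6S,7R)-7-(TBS-oxy)-6-methylocta-2,4-dien-1-ol
Product: 30 (2E,4E,6S,7R)-7-(TBS-oxy)-6-methylocta-2,4-dienal
Conditions: MnO2, CH2Cl2, rt
Reagents that add atoms: none
Why: Manganese dioxide oxidises the allylic alcohol selectively and keeps the diene geometry.

Step 23
Reactants: 30 (2E,4E,6S,7R)-7-(TBS-oxy)-6-methylocta-2,4-dienal
Product: 31 TBS ether of (2R,3S,4E,6E,8E)-9-iodo-3-methylnona-4,6,8-trien-2-ol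
Conditions: CrCl2, CHI3, THF/dioxane, 0 °C to rt, dark
Reagents that add atoms: iodoform, IC(I)I
Why: Takai olefination, in which the geminal dichromium species adds to the aldehyde and eliminates anti-periplanar to give the E-alkenyl iodide.

Step 24
Reactants: 31 TBS ether of (2R,3S,4E,6E,8E)-9-iodo-3-methylnona-4,6,8-trien-2-ol
Product: 32 (2R,3S,4E,6E,8E)-9-iodo-3-methylnona-4,6,8-trien-2-ol
Conditions: HF·pyridine, pyridine, THF, 0 °C to rt, dark
Reagents that add atoms: none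
Why: Buffered fluoride desilylation frees the C27 hydroxyl without harming the trienyl iodide.

**C. C12–C19 dienylstannane**

Step 25
Reactants: 33 (R)-2,2-dimethyl-1,3-dioxolane-4-carbaldehyde
Product: 34 (S)-4-ethynyl-2,2-dimethyl-1,3-dioxolane
Conditions: dimethyl (1-diazo-2-oxopropyl)phosphonate, K2CO3, MeOH, 0 °C to rt
Reagents that add atoms: dimethyl (1-diazo-2-oxopropyl)phosphonate, COP(=O)(OC)C(=[N+]=[N-])C(C)=O
Why: Seyferth–Gilbert homologation with the Ohira–Bestmann reagent converts the aldehyde into the terminal alkyne under conditions mild enough to keep the α-alkoxy stereocentre (future C15).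

Step 26
Reactants: 34 (S)-4-ethynyl-2,2-dimethyl-1,3-dioxolane
Product: 35 (S)-but-3-yne-1,2-diol
Conditions: Dowex 50WX8 (H+), MeOH, rt
Reagents that add atoms: none
Why: Acid-catalysed transketalisation to methanol removes the acetonide.

Step 27
Reactants: 35 (S)-but-3-yne-1,2-diol
Product: 37 (S,Z)-4-iodo-3-methylbut-3-ene-1,2-diol, via alkenylmagnesium chelate 36 (not isolated)
Conditions: MeMgBr (4 equiv), CuI (20 mol %), THF, −10 °C to rt; then I2, −78 to 0 °C
Reagents that add atoms: methylmagnesium bromide, C[Mg]Br; iodine, II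
Why: Copper-catalysed anti-carbomagnesiation of a propargylic alkoxide, in which methyl adds to the proximal alkyne carbon and the distal C–Mg bond is held cis to the carbinol in a five-membered chelate, so iodination with retention gives the Z-iodide (C15 and the future C18 cis).

Step 28
Reactants: 37 (S,Z)-4-iodo-3-methylbut-3-ene-1,2-diol
Product: 38 (S,Z)-1,2-bis(TBS-oxy)-4-iodo-3-methylbut-3-ene
Conditions: TBSCl, imidazole, DMF, rt
Reagents that add atoms: tert-butyldimethylsilyl chloride, CC(C)(C)[Si](C)(C)Cl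
Why: Standard bis-silylation of the diol.

Step 29
Reactants: 38 (S,Z)-1,2-bis(TBS-oxy)-4-iodo-3-methylbut-3-ene
Product: 39 (S,Z)-2-(TBS-oxy)-4-iodo-3-methylbut-3-en-1-ol
Conditions: HF·pyridine, pyridine, THF, 0 °C
Reagents that add atoms: none
Why: Buffered fluoride removes the unhindered primary silyl ether faster than the secondary allylic one flanked by the trisubstituted alkene.

Step 30
Reactants: 39 (S,Z)-2-(TBS-oxy)-4-iodo-3-methylbut-3-en-1-ol
Product: 40 (S,Z)-2-(TBS-oxy)-4-iodo-3-methylbut-3-enal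
Conditions: Dess–Martin periodinane, NaHCO3, CH2Cl2, 0 °C to rt
Reagents that add atoms: none
Why: Dess–Martin oxidation under buffered, non-basic conditions gives the epimerisable α-silyloxy aldehyde, which is used crude.

Step 31
Reactants: 40 (S,Z)-2-(TBS-oxy)-4-iodo-3-methylbut-3-enal
Product: 41 (3R,4S,Z)-4-(TBS-oxy)-6-iodo-5-methylhexa-1,5-dien-3-ol
Conditions: vinylMgBr, THF, −78 °C
Reagents that add atoms: vinylmagnesium bromide, C=C[Mg]Br
Why: Felkin–Anh addition of a non-chelating Grignard reagent anti to the α-silyloxy group should give the 3,4-anti product, setting C14 (R) and leaving exactly the pattern needed later (free C14-OH, protected C15-O).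

Step 32
Reactants: 41 (3R,4S,Z)-4-(TBS-oxy)-6-iodo-5-methylhexa-1,5-dien-3-ol; 42 (E)-1,2-bis(tributylstannyl)ethene
Product: 43 (3R,4S,5Z,7E)-4-(TBS-oxy)-5-methyl-8-(tributylstannyl)octa-1,5,7-trien-3-ol
Conditions: 42 (3 equiv), Pd2(dba)3, AsPh3, CuI, NMP, rt, dark
Reagents that add atoms: none
Why: Stille coupling proceeds with retention at both alkenyl carbons, and the excess of the bis-stannane secures mono-coupling to the dienylstannane.

**D. Assembly and endgame**

Step 33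
Reactants: 23 C1–C11 acid; 32 (2R,3S,4E,6E,8E)-9-iodo-3-methylnona-4,6,8-trien-2-ol
Product: 45 trienyl iodide ester of 23 with 32 (C1–O27 ester), via mixed trichlorobenzoic anhydride 44 (not isolated)
Conditions: 2,4,6-trichlorobenzoyl chloride, Et3N, THF, rt; then 32, DMAP, toluene, rt to 40 °C
Reagents that add atoms: none
Why: Yamaguchi esterification, in which DMAP transfers the hindered acyl group from the mixed anhydride to the secondary alcohol; this acylation of a C27 carbinol by an acid branched at C2 is the standard one in this macrolide family.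

Step 34
Reactants: 45 trienyl iodide ester
Product: 46 C11 primary alcohol (45 without the C11 silyl group)
Conditions: HF·pyridine, pyridine, THF, 0 °C
Reagents that add atoms: none
Why: Buffered fluoride cleaves the single primary silyl ether selectively over the five hindered secondary ones.

Step 35
Reactants: 46 C11 primary alcohol
Product: 47 C11 aldehyde
Conditions: Dess–Martin periodinane, NaHCO3, CH2Cl2, rt
Reagents that add atoms: none
Why: Dess–Martin oxidation is neutral and tolerates the trienyl iodide and the ester.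

Step 36
Reactants: 47 C11 aldehyde
Product: 48 C11 aldoxime (E/Z mixture)
Conditions: NH2OH·HCl, pyridine, EtOH, 0 °C to rt
Reagents that add atoms: hydroxylamine hydrochloride, [Cl-].[NH3+]O
Why: Condensation of the aldehyde with hydroxylamine is faster than β-elimination of the C9 silyloxy group.

Step 37
Reactants: 48 C11 aldoxime; 43 dienylstannane
Product: 49 seco pentaene oxime (16Z,18E,20E,22E,24E) with free C14-OH and terminal C12=C13 vinyl group
Conditions: Pd2(dba)3, AsPh3, DMF/THF, rt, dark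
Reagents that add atoms: none
Why: Stille coupling of an E-alkenyl iodide with an alkenylstannane under neutral conditions forms C19–C20 with retention of every alkene geometry and tolerates the free oxime and alcohol.

Step 38
Reactants: 49 seco pentaene oxime
Product: 52 macrocyclic 2-isoxazoline (28-membered lactone bridged by C11=N–O–C13 with ring CH2 = C12; free C14-OH), via hydroximoyl chloride 50 (not isolated), via nitrile oxide magnesium alkoxide 51 (not isolated)
Conditions: t-BuOCl (1.05 equiv), CH2Cl2, −78 °C, dark; then added over 12 h to iPrOH (6 equiv), EtMgBr (5 equiv), CH2Cl2, 0 °C to rt, 1 mM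
Reagents that add atoms: none
Why: t-BuOCl should chlorinate the aldoxime to 50 at −78 °C faster than it attacks the polyene, and the magnesium base then forms the C14 bromomagnesium alkoxide and eliminates HCl to give nitrile oxide 51, whose oxygen binds the same magnesium. Concerted [3+2] cycloaddition inside this chelate joins C11 to C12 and O to C13; the closest known reactions are macrocyclising intramolecular nitrile oxide–olefin cycloadditions and the magnesium-alkoxide-directed nitrile oxide cycloaddition to secondary allylic alcohols. The isoxazoline closes as a five-membered ring by the cycloaddition itself, and the 28-membered ring closes in the bridged mode, with the tether spanning C3 and C5 of the isoxazoline because the dipole carbon bonds to the terminal alkene carbon. C13 is set by the C14 alkoxide: with the allylic hydrogen inside and the metal-bound oxygen outside, the dipole oxygen is delivered syn to the C14–O bond and gives the 13,14-syn isomer. The step needs chemoselectivity for the C12=C13 vinyl group over the pentaene, O-to-C13 regiochemistry and one alkene face, and all three are secured by the free C14 hydroxyl next to the vinyl group, the only alkene that can react through the accelerated chelated pathway. Slow addition at high dilution should suppress furoxan and oligomer formation.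

Step 39
Reactants: 52 macrocyclic 2-isoxazoline
Product: 54 macrocyclic β-hydroxy ketone (C11 ketone; free C13-OH and C14-OH), via β-hydroxy imine 53 (not isolated)
Conditions: SmI2, THF, 0 °C; then B(OH)3, MeOH/H2O, rt
Reagents that add atoms: water, O
Why: Reductive N–O cleavage by samarium diiodide followed by boric-acid-buffered hydrolysis of the β-hydroxy imine unmasks the aldol-type ketone without touching C13 or the alkenes.

Step 40
Reactants: 54 macrocyclic β-hydroxy ketone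
Product: 55 hexakis-TBS ether of the target (TBS at O1′ O3 O5 O7 O9 O15; free C11 C13 C14 hydroxyls)
Conditions: Et2BOMe, THF/MeOH, −78 °C; NaBH4; AcOH; MeOH azeotrope
Reagents that add atoms: none
Why: Narasaka–Prasad reduction, in which the C13 hydroxyl and the C11 ketone form a six-membered diethylboron chelate and external hydride attacks axially to give the 1,3-syn diol, setting C11 (R); the non-oxidative work-up spares the pentaene and the lactone.

Step 41
Reactants: 55 hexakis-TBS ether of the target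
Product: 56 CNP0269947.1 (target)
Conditions: HF·pyridine, pyridine, THF, 0 °C to rt, dark
Reagents that add atoms: none
Why: Pyridine-buffered fluoride desilylation removes all six silyl ethers under conditions mild enough for the pentaenyl carbinol and the β-hydroxy lactone.

**Compound list**
1 | 3-(TBS-oxy)propan-1-ol | OCCCO[Si](C)(C)C(C)(C)C | starting material
2 | (S)-1-(TBS-oxy)hex-5-en-3-ol | C=CC[C@H](O)CCO[Si](C)(C)C(C)(C)C | intermediate
3 | (S)-4,6-bis(TBS-oxy)hex-1-ene | C=CC[C@H](O[Si](C)(C)C(C)(C)C)CCO[Si](C)(C)C(C)(C)C | intermediate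
4 | (R)-3,5-bis(TBS-oxy)pentanal | O=CC[C@H](O[Si](C)(C)C(C)(C)C)CCO[Si](C)(C)C(C)(C)C | intermediate (not isolated)
5 | (S)-3,5-bis(TBS-oxy)pentan-1-ol | OCC[C@H](O[Si](C)(C)C(C)(C)C)CCO[Si](C)(C)C(C)(C)C | intermediate
6 | (4S,6R)-6,8-bis(TBS-oxy)oct-1-en-4-ol | C=CC[C@H](O)C[C@H](O[Si](C)(C)C(C)(C)C)CCO[Si](C)(C)C(C)(C)C | intermediate
7 | (4S,6R)-4,6,8-tris(TBS-oxy)oct-1-ene | C=CC[C@H](O[Si](C)(C)C(C)(C)C)C[C@H](O[Si](C)(C)C(C)(C)C)CCO[Si](C)(C)C(C)(C)C | intermediate
8 | (3R,5R)-3,5,7-tris(TBS-oxy)heptanal | O=CC[C@H](O[Si](C)(C)C(C)(C)C)C[C@H](O[Si](C)(C)C(C)(C)C)CCO[Si](C)(C)C(C)(C)C | intermediate (not isolated)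
9 | (3S,5R)-3,5,7-tris(TBS-oxy)heptan-1-ol | OCC[C@H](O[Si](C)(C)C(C)(C)C)C[C@H](O[Si](C)(C)C(C)(C)C)CCO[Si](C)(C)C(C)(C)C | intermediate
10 | (4R,6S,8R)-6,8,10-tris(TBS-oxy)dec-1-en-4-ol | C=CC[C@@H](O)C[C@H](O[Si](C)(C)C(C)(C)C)C[C@H](O[Si](C)(C)C(C)(C)C)CCO[Si](C)(C)C(C)(C)C | intermediate
11 | (4R,6S,8R)-4,6,8,10-tetrakis(TBS-oxy)dec-1-ene | C=CC[C@@H](O[Si](C)(C)C(C)(C)C)C[C@H](O[Si](C)(C)C(C)(C)C)C[C@H](O[Si](C)(C)C(C)(C)C)CCO[Si](C)(C)C(C)(C)C | intermediate
12 | (3S,5R,7R)-3,5,7,9-tetrakis(TBS-oxy)nonanal | O=CC[C@@H](O[Si](C)(C)C(C)(C)C)C[C@H](O[Si](C)(C)C(C)(C)C)C[C@H](O[Si](C)(C)C(C)(C)C)CCO[Si](C)(C)C(C)(C)C | intermediate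
13 | methyl 3-oxooctanoate | CCCCCC(=O)CC(=O)OC | starting material
14 | methyl (S)-3-hydroxyoctanoate | CCCCC[C@H](O)CC(=O)OC | intermediate
15 | methyl (S)-3-(TBS-oxy)octanoate | CCCCC[C@H](O[Si](C)(C)C(C)(C)C)CC(=O)OC | intermediate
16 | (S)-3-(TBS-oxy)octanoic acid | CCCCC[C@H](O[Si](C)(C)C(C)(C)C)CC(=O)O | intermediate
17 | (R)-4-benzyloxazolidin-2-one | O=C1N[C@H](Cc2ccccc2)CO1 | starting material
18 | (S)-3-(TBS-oxy)octanoic pivalic anhydride | CCCCC[C@H](O[Si](C)(C)C(C)(C)C)CC(=O)OC(=O)C(C)(C)C | intermediate (not isolated)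
19 | (R)-4-benzyl-3-[(S)-3-(TBS-oxy)octanoyl]oxazolidin-2-one | CCCCC[C@H](O[Si](C)(C)C(C)(C)C)CC(=O)N1[C@H](Cc2ccccc2)COC1=O | intermediate
20 | Evans syn-aldol adduct (C1–C11 acyl oxazolidinone; free C3-OH) | CCCCC[C@H](O[Si](C)(C)C(C)(C)C)[C@H]([C@@H](O)C[C@@H](O[Si](C)(C)C(C)(C)C)C[C@H](O[Si](C)(C)C(C)(C)C)C[C@H](O[Si](C)(C)C(C)(C)C)CCO[Si](C)(C)C(C)(C)C)C(=O)N1[C@H](Cc2ccccc2)COC1=O | intermediate
21 | C1–C11 3-hydroxy acid | CCCCC[C@H](O[Si](C)(C)C(C)(C)C)[C@H]([C@@H](O)C[C@@H](O[Si](C)(C)C(C)(C)C)C[C@H](O[Si](C)(C)C(C)(C)C)C[C@H](O[Si](C)(C)C(C)(C)C)CCO[Si](C)(C)C(C)(C)C)C(=O)O | intermediate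
22 | TBS ester of acid 23 | CCCCC[C@H](O[Si](C)(C)C(C)(C)C)[C@H]([C@@H](O[Si](C)(C)C(C)(C)C)C[C@@H](O[Si](C)(C)C(C)(C)C)C[C@H](O[Si](C)(C)C(C)(C)C)C[C@H](O[Si](C)(C)C(C)(C)C)CCO[Si](C)(C)C(C)(C)C)C(=O)O[Si](C)(C)C(C)(C)C | intermediate (not isolated)
23 | (2R,3S,5S,7R,9R)-3,5,7,9,11-pentakis(TBS-oxy)-2-[(S)-1-(TBS-oxy)hexyl]undecanoic acid | CCCCC[C@H](O[Si](C)(C)C(C)(C)C)[C@H]([C@@H](O[Si](C)(C)C(C)(C)C)C[C@@H](O[Si](C)(C)C(C)(C)C)C[C@H](O[Si](C)(C)C(C)(C)C)C[C@H](O[Si](C)(C)C(C)(C)C)CCO[Si](C)(C)C(C)(C)C)C(=O)O | intermediate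
24 | methyl (R)-3-hydroxybutanoate | C[C@@H](O)CC(=O)OC | starting material
25 | methyl (2R,3R)-3-hydroxy-2-methylbutanoate | C[C@@H](O)[C@@H](C)C(=O)OC | intermediate
26 | methyl (2R,3R)-3-(TBS-oxy)-2-methylbutanoate | C[C@@H](O[Si](C)(C)C(C)(C)C)[C@@H](C)C(=O)OC | intermediate
27 | (2R,3R)-3-(TBS-oxy)-2-methylbutanal | C[C@@H](O[Si](C)(C)C(C)(C)C)[C@@H](C)C=O | intermediate
28 | ethyl (2E,4E,6S,7R)-7-(TBS-oxy)-6-methylocta-2,4-dienoate | C[C@@H](O[Si](C)(C)C(C)(C)C)[C@@H](C)/C=C/C=C/C(=O)OCC | intermediate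
29 | (2E,4E,6S,7R)-7-(TBS-oxy)-6-methylocta-2,4-dien-1-ol | C[C@@H](O[Si](C)(C)C(C)(C)C)[C@@H](C)/C=C/C=C/CO | intermediate
30 | (2E,4E,6S,7R)-7-(TBS-oxy)-6-methylocta-2,4-dienal | C[C@@H](O[Si](C)(C)C(C)(C)C)[C@@H](C)/C=C/C=C/C=O | intermediate
31 | TBS ether of (2R,3S,4E,6E,8E)-9-iodo-3-methylnona-4,6,8-trien-2-ol | C[C@@H](O[Si](C)(C)C(C)(C)C)[C@@H](C)/C=C/C=C/C=C/I | intermediate
32 | (2R,3S,4E,6E,8E)-9-iodo-3-methylnona-4,6,8-trien-2-ol | C[C@@H](O)[C@@H](C)/C=C/C=C/C=C/I | intermediate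
33 | (R)-2,2-dimethyl-1,3-dioxolane-4-carbaldehyde | O=C[C@H]1COC(C)(C)O1 | starting material
34 | (S)-4-ethynyl-2,2-dimethyl-1,3-dioxolane | C#C[C@H]1COC(C)(C)O1 | intermediate
35 | (S)-but-3-yne-1,2-diol | C#C[C@H](O)CO | intermediate
36 | (Z)-alkenylmagnesium bromide bis(bromomagnesium alkoxide) of 37 (Mg in place of I) | C/C(=C/[Mg]Br)[C@H](O[Mg]Br)CO[Mg]Br | intermediate (not isolated)
37 | (S,Z)-4-iodo-3-methylbut-3-ene-1,2-diol | C/C(=C/I)[C@H](O)CO | intermediate
38 | (S,Z)-1,2-bis(TBS-oxy)-4-iodo-3-methylbut-3-ene | C/C(=C/I)[C@H](O[Si](C)(C)C(C)(C)C)CO[Si](C)(C)C(C)(C)C | intermediate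
39 | (S,Z)-2-(TBS-oxy)-4-iodo-3-methylbut-3-en-1-ol | C/C(=C/I)[C@H](O[Si](C)(C)C(C)(C)C)CO | intermediate
40 | (S,Z)-2-(TBS-oxy)-4-iodo-3-methylbut-3-enal | C/C(=C/I)[C@H](O[Si](C)(C)C(C)(C)C)C=O | intermediate
41 | (3R,4S,Z)-4-(TBS-oxy)-6-iodo-5-methylhexa-1,5-dien-3-ol | C/C(=C/I)[C@H](O[Si](C)(C)C(C)(C)C)[C@H](O)C=C | intermediate
42 | (E)-1,2-bis(tributylstannyl)ethene | CCCC[Sn](CCCC)(CCCC)/C=C/[Sn](CCCC)(CCCC)CCCC | starting material
43 | (3R,4S,5Z,7E)-4-(TBS-oxy)-5-methyl-8-(tributylstannyl)octa-1,5,7-trien-3-ol | CCCC[Sn](CCCC)(CCCC)/C=C/C=C(/C)[C@H](O[Si](C)(C)C(C)(C)C)[C@H](O)C=C | intermediate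
44 | mixed anhydride of 23 with 2,4,6-trichlorobenzoic acid | CCCCC[C@H](O[Si](C)(C)C(C)(C)C)[C@H]([C@@H](O[Si](C)(C)C(C)(C)C)C[C@@H](O[Si](C)(C)C(C)(C)C)C[C@H](O[Si](C)(C)C(C)(C)C)C[C@H](O[Si](C)(C)C(C)(C)C)CCO[Si](C)(C)C(C)(C)C)C(=O)OC(=O)c1c(Cl)cc(Cl)cc1Cl | intermediate (not isolated)
45 | trienyl iodide ester of 23 with 32 | CCCCC[C@H](O[Si](C)(C)C(C)(C)C)[C@H]([C@@H](O[Si](C)(C)C(C)(C)C)C[C@@H](O[Si](C)(C)C(C)(C)C)C[C@H](O[Si](C)(C)C(C)(C)C)C[C@H](O[Si](C)(C)C(C)(C)C)CCO[Si](C)(C)C(C)(C)C)C(=O)O[C@H](C)[C@@H](C)/C=C/C=C/C=C/I | intermediate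
46 | C11 primary alcohol of 45 | CCCCC[C@H](O[Si](C)(C)C(C)(C)C)[C@H]([C@@H](O[Si](C)(C)C(C)(C)C)C[C@@H](O[Si](C)(C)C(C)(C)C)C[C@H](O[Si](C)(C)C(C)(C)C)C[C@H](O[Si](C)(C)C(C)(C)C)CCO)C(=O)O[C@H](C)[C@@H](C)/C=C/C=C/C=C/I | intermediate
47 | C11 aldehyde | CCCCC[C@H](O[Si](C)(C)C(C)(C)C)[C@H]([C@@H](O[Si](C)(C)C(C)(C)C)C[C@@H](O[Si](C)(C)C(C)(C)C)C[C@H](O[Si](C)(C)C(C)(C)C)C[C@H](O[Si](C)(C)C(C)(C)C)CC=O)C(=O)O[C@H](C)[C@@H](C)/C=C/C=C/C=C/I | intermediate
48 | C11 aldoxime | CCCCC[C@H](O[Si](C)(C)C(C)(C)C)[C@H]([C@@H](O[Si](C)(C)C(C)(C)C)C[C@@H](O[Si](C)(C)C(C)(C)C)C[C@H](O[Si](C)(C)C(C)(C)C)C[C@H](O[Si](C)(C)C(C)(C)C)CC=NO)C(=O)O[C@H](C)[C@@H](C)/C=C/C=C/C=C/I | intermediate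
49 | seco pentaene oxime | CCCCC[C@H](O[Si](C)(C)C(C)(C)C)[C@H]([C@@H](O[Si](C)(C)C(C)(C)C)C[C@@H](O[Si](C)(C)C(C)(C)C)C[C@H](O[Si](C)(C)C(C)(C)C)C[C@H](O[Si](C)(C)C(C)(C)C)CC=NO)C(=O)O[C@H](C)[C@@H](C)/C=C/C=C/C=C/C=C/C=C(/C)[C@H](O[Si](C)(C)C(C)(C)C)[C@H](O)C=C | intermediate
50 | C11 hydroximoyl chloride of 49 | CCCCC[C@H](O[Si](C)(C)C(C)(C)C)[C@H]([C@@H](O[Si](C)(C)C(C)(C)C)C[C@@H](O[Si](C)(C)C(C)(C)C)C[C@H](O[Si](C)(C)C(C)(C)C)C[C@H](O[Si](C)(C)C(C)(C)C)CC(Cl)=NO)C(=O)O[C@H](C)[C@@H](C)/C=C/C=C/C=C/C=C/C=C(/C)[C@H](O[Si](C)(C)C(C)(C)C)[C@H](O)C=C | intermediate (not isolated)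
51 | C11 nitrile oxide with C14 bromomagnesium alkoxide | CCCCC[C@H](O[Si](C)(C)C(C)(C)C)[C@H]([C@@H](O[Si](C)(C)C(C)(C)C)C[C@@H](O[Si](C)(C)C(C)(C)C)C[C@H](O[Si](C)(C)C(C)(C)C)C[C@H](O[Si](C)(C)C(C)(C)C)CC#[N+][O-])C(=O)O[C@H](C)[C@@H](C)/C=C/C=C/C=C/C=C/C=C(/C)[C@H](O[Si](C)(C)C(C)(C)C)[C@H](O[Mg]Br)C=C | intermediate (not isolated)
52 | macrocyclic 2-isoxazoline | CCCCC[C@H](O[Si](C)(C)C(C)(C)C)[C@H]1C(=O)O[C@H](C)[C@@H](C)/C=C/C=C/C=C/C=C/C=C(/C)[C@H](O[Si](C)(C)C(C)(C)C)[C@H](O)[C@@H]2CC(=NO2)C[C@@H](O[Si](C)(C)C(C)(C)C)C[C@@H](O[Si](C)(C)C(C)(C)C)C[C@H](O[Si](C)(C)C(C)(C)C)C[C@@H]1O[Si](C)(C)C(C)(C)C | intermediate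
53 | macrocyclic C11 imine (β-hydroxy imine) | CCCCC[C@H](O[Si](C)(C)C(C)(C)C)[C@H]1C(=O)O[C@H](C)[C@@H](C)/C=C/C=C/C=C/C=C/C=C(/C)[C@H](O[Si](C)(C)C(C)(C)C)[C@H](O)[C@@H](O)CC(=N)C[C@@H](O[Si](C)(C)C(C)(C)C)C[C@@H](O[Si](C)(C)C(C)(C)C)C[C@H](O[Si](C)(C)C(C)(C)C)C[C@@H]1O[Si](C)(C)C(C)(C)C | intermediate (not isolated)
54 | macrocyclic C11 ketone (β-hydroxy ketone) | CCCCC[C@H](O[Si](C)(C)C(C)(C)C)[C@H]1C(=O)O[C@H](C)[C@@H](C)/C=C/C=C/C=C/C=C/C=C(/C)[C@H](O[Si](C)(C)C(C)(C)C)[C@H](O)[C@@H](O)CC(=O)C[C@@H](O[Si](C)(C)C(C)(C)C)C[C@@H](O[Si](C)(C)C(C)(C)C)C[C@H](O[Si](C)(C)C(C)(C)C)C[C@@H]1O[Si](C)(C)C(C)(C)C | intermediate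
55 | hexakis-TBS ether of the target (free C11 C13 C14 hydroxyls) | CCCCC[C@H](O[Si](C)(C)C(C)(C)C)[C@H]1C(=O)O[C@H](C)[C@@H](C)/C=C/C=C/C=C/C=C/C=C(/C)[C@H](O[Si](C)(C)C(C)(C)C)[C@H](O)[C@@H](O)C[C@@H](O)C[C@@H](O[Si](C)(C)C(C)(C)C)C[C@@H](O[Si](C)(C)C(C)(C)C)C[C@H](O[Si](C)(C)C(C)(C)C)C[C@@H]1O[Si](C)(C)C(C)(C)C | intermediate
56 | CNP0269947.1 | CCCCC[C@H](O)[C@H]1C(=O)O[C@H](C)[C@@H](C)/C=C/C=C/C=C/C=C/C=C(/C)[C@H](O)[C@H](O)[C@@H](O)C[C@@H](O)C[C@@H](O)C[C@@H](O)C[C@H](O)C[C@@H]1O | target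

**Step count and risks**
Total step count: 41.
Longest linear sequence: 21 steps (steps 1–9, 14–16 and 33–41, from 1 through 12, 23, 45 and 52 to 56).

Three steps most likely to fail:

1. Step 38. The processes at risk are electrophilic chlorination of the pentaene in competition with the oxime, bimolecular capture of the nitrile oxide (furoxan, oligomers) instead of 28-membered closure, and loss of facial control if the magnesium chelate is not kept in the macrocyclic transition state. Fallback: the cycloaddition is run between two molecules before the pentaene exists, and the ring is then closed by a Stille coupling. The fallback sets out from 48 and 43. Oxime 48 is chlorinated (t-BuOCl, CH2Cl2, −78 °C) to the hydroximoyl chloride F1. F1 is added to the bromomagnesium alkoxide of 43 (iPrOH, EtMgBr, CH2Cl2, 0 °C), where the nitrile oxide F2 adds under the same alkoxide direction to give the acyclic isoxazoline F3. Intramolecular Stille coupling of F3 (Pd2(dba)3, AsPh3, DMF/THF, rt, high dilution) then forms C19–C20 and comes back to the route at 52.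

2. Step 39. The processes at risk are electron transfer from SmI2 to the pentaene (reduction, E/Z scrambling) and retro-aldol cleavage or β-elimination of the C9 silyloxy group at the new β-hydroxy ketone during imine hydrolysis. Fallback: N–O cleavage and the syn-reduction are moved ahead of pentaene formation. The fallback sets out from 48 and 43 and passes through the acyclic isoxazoline F3 described above. SmI2 (THF, 0 °C) then B(OH)3 (MeOH/H2O) convert F3 into the acyclic β-hydroxy ketone F4. Et2BOMe/NaBH4 (THF/MeOH, −78 °C) gives the acyclic syn-diol F5. Intramolecular Stille coupling of F5 (Pd2(dba)3, AsPh3, high dilution) comes back to the route at 55.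

3. Step 31. The processes at risk are poor facial selectivity of the Felkin–Anh addition and base-induced epimerisation or double-bond migration of the α-silyloxy-β,γ-unsaturated aldehyde. Fallback: C14 is set by reagent control through a Sharpless epoxidation and reductive transposition. The fallback sets out from 40. Wittig reaction with Ph3P=CHCO2Et (CH2Cl2, rt) gives the enoate F6. DIBAL (CH2Cl2, −78 °C) gives the allylic alcohol F7. Sharpless asymmetric epoxidation (Ti(OiPr)4, L-(+)-diisopropyl tartrate, t-BuOOH, 4 Å sieves, CH2Cl2, −20 °C) gives the epoxy alcohol F8. I2, PPh3 and imidazole (THF, 0 °C) give the epoxy iodide F9. Zinc dust (EtOH/AcOH, 50 °C) opens F9 reductively with retention at C14 and comes back to the route at 41.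

Further compounds
F1 | step 38 | C11 hydroximoyl chloride of 48 | CCCCC[C@H](O[Si](C)(C)C(C)(C)C)[C@H]([C@@H](O[Si](C)(C)C(C)(C)C)C[C@@H](O[Si](C)(C)C(C)(C)C)C[C@H](O[Si](C)(C)C(C)(C)C)C[C@H](O[Si](C)(C)C(C)(C)C)CC(Cl)=NO)C(=O)O[C@H](C)[C@@H](C)/C=C/C=C/C=C/I
F2 | step 38 | C11 nitrile oxide from F1 | CCCCC[C@H](O[Si](C)(C)C(C)(C)C)[C@H]([C@@H](O[Si](C)(C)C(C)(C)C)C[C@@H](O[Si](C)(C)C(C)(C)C)C[C@H](O[Si](C)(C)C(C)(C)C)C[C@H](O[Si](C)(C)C(C)(C)C)CC#[N+][O-])C(=O)O[C@H](C)[C@@H](C)/C=C/C=C/C=C/I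
F3 | step 38 | acyclic isoxazoline carrying the trienyl iodide and the dienylstannane | CCCCC[C@H](O[Si](C)(C)C(C)(C)C)[C@H]([C@@H](O[Si](C)(C)C(C)(C)C)C[C@@H](O[Si](C)(C)C(C)(C)C)C[C@H](O[Si](C)(C)C(C)(C)C)C[C@H](O[Si](C)(C)C(C)(C)C)CC1=NO[C@@H](C1)[C@@H](O)[C@@H](O[Si](C)(C)C(C)(C)C)\C(C)=C/C=C/[Sn](CCCC)(CCCC)CCCC)C(=O)O[C@H](C)[C@@H](C)/C=C/C=C/C=C/I
F4 | step 39 | acyclic β-hydroxy ketone (C11 ketone) | CCCCC[C@H](O[Si](C)(C)C(C)(C)C)[C@H]([C@@H](O[Si](C)(C)C(C)(C)C)C[C@@H](O[Si](C)(C)C(C)(C)C)C[C@H](O[Si](C)(C)C(C)(C)C)C[C@H](O[Si](C)(C)C(C)(C)C)CC(=O)C[C@H](O)[C@@H](O)[C@@H](O[Si](C)(C)C(C)(C)C)\C(C)=C/C=C/[Sn](CCCC)(CCCC)CCCC)C(=O)O[C@H](C)[C@@H](C)/C=C/C=C/C=C/I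
F5 | step 39 | acyclic C11,C13-syn diol | CCCCC[C@H](O[Si](C)(C)C(C)(C)C)[C@H]([C@@H](O[Si](C)(C)C(C)(C)C)C[C@@H](O[Si](C)(C)C(C)(C)C)C[C@H](O[Si](C)(C)C(C)(C)C)C[C@H](O[Si](C)(C)C(C)(C)C)C[C@H](O)C[C@H](O)[C@@H](O)[C@@H](O[Si](C)(C)C(C)(C)C)\C(C)=C/C=C/[Sn](CCCC)(CCCC)CCCC)C(=O)O[C@H](C)[C@@H](C)/C=C/C=C/C=C/I
F6 | step 31 | ethyl (R,2E,5Z)-4-(TBS-oxy)-6-iodo-5-methylhexa-2,5-dienoate | C/C(=C/I)[C@H](O[Si](C)(C)C(C)(C)C)/C=C/C(=O)OCC
F7 | step 31 | (R,2E,5Z)-4-(TBS-oxy)-6-iodo-5-methylhexa-2,5-dien-1-ol | C/C(=C/I)[C@H](O[Si](C)(C)C(C)(C)C)/C=C/CO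
F8 | step 31 | {(2S,3R)-3-[(S,Z)-1-(TBS-oxy)-3-iodo-2-methylallyl]oxiran-2-yl}methanol | C/C(=C/I)[C@H](O[Si](C)(C)C(C)(C)C)[C@@H]1O[C@H]1CO
F9 | step 31 | epoxy iodide from F8 (CH2I in place of CH2OH) | C/C(=C/I)[C@H](O[Si](C)(C)C(C)(C)C)[C@@H]1O[C@H]1CI
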